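The runs were generated by integration with made-up constants; the scatter is artificial.

**Pool first.** Add up the larch readings before you divide: those of isomer of the product A run from 0 % to 1.7 %, with a scatter of 0.5 percentage points.

| flask | substrate | remark | time |
|---|---|---|---|
| larch | 0.20 M | run made earlier |  |
| flask | 0.40 M |  | 20 h |

larch run (percent of the substrate charged)

| time / h | isomer of the product A / % | target / % |
|---|---|---|
| 0.667 | 0 | 21.2 |
| 1.33 | 0 | 35.4 |
| 2.00 | 1.2 | 45.4 |
| 2.50 | 0.9 | 52.5 |
| 3.00 | 1.4 | 56.3 |
| 4.00 | 1.7 | 62.5 |

(standard deviation of a reading: 0.5 percentage points)

- share of isomer of the product A in isomer of the product A plus target at 1.5 min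
- share of isomer of the product A in isomer of the product A plus target at 20 h

- the numbers in the tables scatter with a standard deviation of 0.5 percentage points
- a reading or a percentage of target counts all its forms, free or not

**Bench rule.** Two products made side by side by steps of the same order, with neither consumed, stay in a fixed ratio (the selectivity factor), and the charge drops out. So take the pooled share, the sum of the isomer of the product A readings over the sum of those readings and the target readings: 1.87 %, give or take 0.44 points. The zero at 1.33 h is weak evidence against it: beside 35.4 % of target, the pooled share asks for 0.675 % of isomer of the product A, against a scatter of 0.5 points.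

**The border.** The larch readings end at 4.00 h, and 20 h lies 5.00 times later, so whether target stays unconsumed that long lies beyond them. My reckoning for the flask is 1.87 % at both asked times, and I trust the later figure less.

**Forecast.** The forecast, “I lean sequential but hedge”, gives 0.3 % at 1.5 min, less than my figure, and 12 % at 20 h, more than my figure.

**The result.** The flask gives 1.72 % at 1.5 min and 3.91 % at 20 h, which is 2.09 times the pooled share. Its target reaches 66.2 % at 7.49 h and stands at 58.8 % at 20.0 h. At the pooled share, that target goes with 1.12 % of isomer of the product A, while the flask holds 2.40 %.

    substrate ⇌ dormant form (K = 0.720, k = 1.40 × 10⁻⁴ /min)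
    substrate ⇌ isomer of the product A (K = 1.10, k = 1.10 × 10⁻⁴ /min)
    substrate + target ⇌ idle adduct, settled at all times (K = 1.20 /M)
    substrate ⇌ isomer of the product B (K = 0.450, k = 7.30 × 10⁻⁵ /min)
    substrate ⇌ target (K = 6.10, k = 0.00630 /min)
    target ⇌ isomer of the product C (K = 0.530, k = 6.20 × 10⁻⁴ /min)

**Neighbour flask.** Charged with 0.16 M, the neighbour flask gets 1.87 % from the pooled share, and its 58.9 % of target at 20 h goes with 1.12 % of isomer of the product A. Computed, it gives 1.72 % at 1.5 min and 4.03 % at 20 h, with 2.47 % of that isomer.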